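Target and starting material together should stay at the charge, and the last ash reading gives 25% and 75%. So the fraction left is one minus the fraction made, and you can reckon with a single rate.

| flask | starting material | second substrate | enzyme | remark | time |
|---|---|---|---|---|---|
| maple | 0.20 M | 0.40 M | 0.066 mM | run made earlier |  |
| ash | 0.20 M | 0.40 M | 0.23 mM | run made earlier |  |
| elm | 0.14 M | 0.40 M | 0.20 mM | run made earlier |  |
| amber | 0.050 M | 0.400 M | 0.050 mM |  | 6.0 h |
| blue | 0.20 M | 0.400 M | 0.20 mM |  | 6.0 h |

- maple (time / h: target / %, starting material / %): 1.00: 0, 100; 2.00: 4, 95; 3.00: 8, 94; 4.00: 10, 92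
- ash (time / h: target / %, starting material / %): 0.333: 3, 99; 0.833: 5, 92; 2.00: 13, 90; 4.00: 25, 75
- elm (time / h: target / %, starting material / %): 1.00: 5, 97; 2.00: 15, 84; 3.00: 22, 83; 4.00: 29, 69

(scatter of a reading: 2 percentage points)

- the numbers in the tables scatter by 2 percentage points (one standard deviation)
- steps that have been proposed: starting material + enzyme <-> complex A; complex A -> enzyme + target; second substrate + enzyme <-> complex B; complex B -> enzyme + second product; enzyme -> spent catalyst A; 2 complex B -> spent catalyst B; enzyme <-> dormant form

* which of the two ends with the higher amount of target, in percent of the starting material charged ("neither" if they lie within 2 percentage points) (amber / blue / neither)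
* target at the end, in percent of the starting material charged, amber
* target at the end, in percent of the starting material charged, blue

The bench rule is to count turnovers. Divide the target made by the enzyme charged and by the time. The last ash reading gives 54.3 h⁻¹, the last elm reading 50.8 h⁻¹. Maple gives 75.8 h⁻¹, but from 10% with that same scatter, so I set it aside. The mean of the other two is 52.5 h⁻¹: this turnover rate T, target made per enzyme charged per hour (the turnover frequency), is what I carry. Between those charges it looks zero-order in starting material.

Then the fraction made is T times c(enzyme) times time over c(starting material). For blue that is 31.5%, leaving 68.5%, so c(starting material) ends at 0.137 M.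

Here is the border. The lowest c(starting material) read so far is elm's last, 0.0966 M. Blue stays above it. Amber has blue's ratio of enzyme to starting material, so the rule prints 31.5% again, but amber starts at 0.518 of that lowest value. T is untested there, and I expect less.

The forecast says blue, with 31% for blue and 25% for amber, since at low charge “starting material competes less well with the second substrate”.

    starting material + enzyme ⇌ complex A (K = 270 M⁻¹, k = 4500 M⁻¹ h⁻¹)
    complex A → enzyme + target (k = 66.0 h⁻¹)
    second substrate + enzyme ⇌ complex B (K = 1.40 M⁻¹, k = 32000 M⁻¹ h⁻¹)
    complex B → enzyme + second product (k = 1800 h⁻¹)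
    enzyme → spent catalyst A (k = 0.100 h⁻¹)
    2 complex B → spent catalyst B (k = 520 M⁻¹ h⁻¹)
    enzyme ⇌ dormant form (K = 1.50, k = 0.130 h⁻¹)

Blue gives 32.2% and amber 21.0%, so blue ends higher; the division printed 31.5% for both flasks, close to blue's value and above amber's. At 3.00 h, complex A held 81.3% of the catalyst charged in blue and 52.8% in amber. Blue's mean turnover rate is 53.6 h⁻¹; amber's is 35.1 h⁻¹, or 0.669 of T.

A neighbour of amber, charged with 0.085 M of starting material, lies just under the lowest value, and T gives it 18.5%. The computed flask gives 15.5%, a mean rate of 43.9 h⁻¹.

The earlier runs and the new flask come from a simulation with made-up constants; the scatter is artificial.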